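## The problem

The target is a heliangolide-type germacranolide. It has a ten-membered carbocycle (C1–C10) with a trans-fused α-methylene-γ-butyrolactone across C6–C7 (lactone oxygen on C6, exocyclic C11=C13), a Z-trisubstituted C4=C5 olefin, and an epoxide on C1/C10 derived from an E-olefin. O3 carries a (2R)-2-methylbutanoate and O8 a (2S,3R)-2,3-dimethyloxirane-2-carboxylate.

Six stereocentres sit on the ring (1R, 3S, 6R, 7R, 8R, 10R) and three in the acyl groups. C6 can direct C7 through the face of a butenolide, and C7 and C8 arise together when the C7–C8 bond is made. C3 is insulated from C6 by the planar olefin and from the epoxide by the C2 methylene, so C3, C6 and C1/C10 must each be set by a reagent. The acyl stereocentres are best brought in with the finished acids.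

The groups that will not survive rough treatment are:
- the α-methylene lactone (Michael acceptor);
- the trisubstituted epoxide and the glycidic ester (acid);
- the γ-hydrogen of any butenolide intermediate (base);
- the two allylic esters;
- any C8 aldehyde, which is β,γ-epoxy and eliminates with base.

A medium ring with a Z-trisubstituted olefin cannot be closed directly with reliable geometric control. The feature that solves this is that C4=C5 is flanked by two oxygen-bearing carbons, C3 and C6. One silicon atom can bridge O3 and O6, so that C4 and C5 end up in a seven-membered 1,3-dioxa-2-silacycloheptene, which can hold only a cis double bond.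

## Retrosynthesis

**C8–O bond.** The hindered O8 ester of 38 is cut at the alkyl–oxygen bond, not the acyl–oxygen bond, giving the 8-epi alcohol 37 (8S) and the glycidic acid 21. This cut is preferred because the ring closure below is expected to give the 8S alcohol, so a Mitsunobu inversion uses that outcome instead of fighting it. The forward step must invert cleanly and must not eliminate toward C7. Acid 21 goes back by oxidation to the epoxy alcohol 20 and by Sharpless epoxidation to tiglyl alcohol 19.

**C7–C8 bond.** Opening the ten-membered ring of 37 between C7 and C8 gives the bromomethyl butenolide aldehyde 35. In the forward direction an allylchromium adds through C7, so the ring, the C7–C8 bond and the exocyclic methylene arise in one step. Cutting here, not at C2–C3 or C9–C10, keeps the epoxide and both olefins inside finished fragments and lets C6 steer C7. Compound 35 has no medium ring. The forward reaction needs high dilution and face selection on both partners.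

**Functional-group changes on the butenolide.** 35 comes from alcohol 34, that from PMB ether 33, the bromide from alcohol 32, and that from silyl ether 31. The O3 ester of 31 is cut to butenolide alcohol 29 and (2R)-2-methylbutanoic acid 30. The order is set by sensitivity: the aldehyde is made last, and the PMB ether is removed oxidatively because the allylic bromide would not tolerate fluoride or base.

**Lactone C12–O6.** 29 is traced to triol 26 by oxidative lactonisation of a Z-2-ene-1,4-diol, and 26 to the silaketal 25 by fluoride.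
- C12 is carried as a silyl-protected primary alcohol, not as an ester. A Z-γ-hydroxy enoate would lactonise as soon as the C6 hydroxyl was free, and O6 could then no longer be bound to silicon.
- Lactonisation after removal of silicon ties up O6 and so distinguishes it from O3 without a protecting group.
- Silicon must leave before the ten-membered ring is closed: in 25 the C2 and C7 substituents leave the dioxasilepine ring on opposite faces and cannot be bridged.

**C4=C5 (key disconnection).** 25 is opened across C4=C5 to the bis(allyloxy)silane 24. Compared with a Wittig-type or cross-coupling construction of this olefin, the tethered metathesis needs no geometric selectivity, because the seven-membered ring enforces Z. It also joins the two halves of the molecule. The forward reaction must close onto a 1,1-disubstituted olefin.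

**Si–O bonds.** 24 is cut at both Si–O bonds into fragment 2 (18), dichlorodiisopropylsilane 22 and fragment 1 (8), joined stepwise through the chlorosilane 23. Both carbinol centres are already in place, so no diastereoselection is asked of the coupling.

**Fragment 1.** 8 is cut at C6–C7 into acrolein 7 and the alkenyl iodide 6 (asymmetric Nozaki–Hiyama–Kishi alkenylation). 6 goes back through alcohol 5 and ester 4 to the β-iodo Morita–Baylis–Hillman adduct 3 of methyl propiolate 1 and formaldehyde 2. The iodoacrylate geometry is what later places the future C12 cis to C6.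

**Fragment 2.** The epoxide of 18 is removed to give the diene alcohol 17 (Shi epoxidation, reagent control). 17 is cut at C3–C4 into aldehyde 15 and 2-bromopropene 16 (asymmetric alkenylation). 15 comes from alcohol 14, which is assembled from alkyne 10 and oxirane 11 by Negishi carboalumination; this fixes the E geometry of C1=C10. 10 is the PMB ether of but-3-yn-1-ol 9.

## Roads not taken

**Alternative 1:** The ring is cut at C1–C2. In the forward step a nitrile oxide at C1, made in situ from an aldoxime, adds to the terminal C2=C3 bond of a Z-diene and gives the isoxazoline-bridged ten-membered ring A1.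
- Merits: the ring is closed by a C–C bond under neutral conditions. C6, C7 and C8 are already fixed in a preformed lactone, so the C8 question that the chosen plan faces in its ring closure does not arise. In this respect the road is better.
- Weak points: the bridged regiochemistry (carbon to C2, oxygen to C3 inside a ten-membered ring) must win over the fused mode and over nitrile oxide dimerisation. C3 is set only by the conformation of the closing macrocycle. The Z-geometry must be built earlier on a conjugated diene.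
- After ring closure A1 still needs a long sequence on a sensitive ring: N–O cleavage to a β-hydroxy ketone that can eliminate into conjugation with C4=C5, selective reduction at C1, closure of the epoxide from the C10 oxygen, and α-methylenation of the lactone.
- Against the preset C8, the chosen plan sets C3 and the epoxide by reagent control on small fragments and an olefin geometry that is not a selectivity question. It pays with an inversion at C8.

**Alternative 2:** The cut is again C7–C8, but made by a Wittig–Still [2,3]-shift. Tin–lithium exchange at C8 gives an α-alkoxy carbanion that attacks C7 of an allylic ether, the O–C13 bond breaks, and a thirteen-membered cyclic ether contracts to the ten-membered alcohol A2.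
- Merits: one step at low temperature forms C7–C8, the C8 hydroxyl and the C11=C13 methylene. A ring contraction needs no high dilution, which the chromium ring closure of the chosen plan does; on this point the road is at least as good.
- Weak points: the organolithium excludes lactone, esters and epoxide. In A2, C12 is still a silyl ether and C1=C10 still an olefin, so C12 must be oxidised and lactonised afterwards. The C1=C10 olefin must then be epoxidised with site and face selectivity next to C4=C5 and C11=C13, controlled only by ring conformation. The relative configuration at C7/C8 depends on the sigmatropic transition state inside a macrocycle and on the configuration of the stannane carbon, and a [1,2]-shift can compete.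
- The chosen plan carries a reagent-controlled epoxide from the start and needs no late epoxidation.

**Alternative 3:** The ring is cut at C3–C4. A Z-alkenyl iodide at C4 adds to a C3 aldehyde under CrCl2 with catalytic NiCl2 and closes the ring onto a finished lactone and epoxide, giving the C3 alcohol A3.
- Merits: this is the most convergent road. Only one stereocentre is made in the ring closure, C8 and the methylene lactone are preset, and A3 is only two acylations and one desilylation from the target. In step count after ring closure and in the security of C8 it is better than the chosen plan.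
- Weak points: the C3 configuration is decided by a macrocyclic addition, and correction at an allylic carbinol is delicate. The Z-trisubstituted alkenyl iodide next to the C6 carbinol must be made with geometric control and carried through the lactone synthesis, so the geometric problem is moved, not removed. The C3 aldehyde is again β,γ-epoxy.
- The chosen plan sets against this an olefin geometry enforced by ring size, a C3 centre made by a reagent on a small fragment, and a simple O–Si–O union of two fragments. It accepts in return the uncertain C8 and a longer protecting-group sequence.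

Key step: step 14

## Route

Remark: locants C1–C15 used for all intermediates are those of the germacrane skeleton of the target; (2R)-2-methylbutanoic acid 30 and (2E)-2-methylbut-2-en-1-ol 19 are taken as purchasable in stereochemically pure form.

Step 1
Reactants: 1 methyl prop-2-ynoate; 2 formaldehyde
Product: 3 methyl (2Z)-2-(hydroxymethyl)-3-iodoprop-2-enoate
Conditions: MgI2 (1.2 equiv), CH2Cl2, 0 °C; CH2O (gas, from paraformaldehyde); aq. NH4Cl
Reagents that add atoms: magnesium diiodide, [Mg+2].[I-].[I-]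
Why: β-Iodo Morita–Baylis–Hillman reaction: iodide adds to the MgI2-activated propiolate and the iodoallenolate is hydroxymethylated at the α-carbon; at 0 °C the Z isomer (iodine cis to the ester) is the expected thermodynamic product. The reaction is established for other aldehydes and is applied here to formaldehyde.

Step 2
Reactants: 3 methyl (2Z)-2-(hydroxymethyl)-3-iodoprop-2-enoate
Product: 4 methyl (2Z)-2-({[tert-butyl(diphenyl)silyl]oxy}methyl)-3-iodoprop-2-enoate
Conditions: TBDPSCl, imidazole, CH2Cl2, 0 °C to rt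
Reagents that add atoms: tert-butyl(chloro)diphenylsilane, CC(C)(C)[Si](Cl)(c1ccccc1)c1ccccc1
Why: Imidazole-promoted silylation of the primary alcohol (the future C13 oxygen); TBDPS is chosen because it must outlast a primary TBS ether and the silaketal in step 15.

Step 3
Reactants: 4 methyl (2Z)-2-({[tert-butyl(diphenyl)silyl]oxy}methyl)-3-iodoprop-2-enoate
Product: 5 (2E)-2-({[tert-butyl(diphenyl)silyl]oxy}methyl)-3-iodoprop-2-en-1-ol
Conditions: iBu2AlH (2.2 equiv), CH2Cl2, −78 °C; aq. potassium sodium tartrate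
Reagents that add atoms: none
Why: 1,2-Reduction of the ester to the allylic alcohol at −78 °C leaves the carbon–iodine bond and the olefin geometry untouched; the new CH2OH (future C12) is cis to iodine.

Step 4
Reactants: 5 (2E)-2-({[tert-butyl(diphenyl)silyl]oxy}methyl)-3-iodoprop-2-en-1-ol
Product: 6 tert-butyl{[(2E)-2-({[tert-butyl(diphenyl)silyl]oxy}methyl)-3-iodoprop-2-en-1-yl]oxy}dimethylsilane
Conditions: TBSCl, imidazole, CH2Cl2, 0 °C to rt
Reagents that add atoms: tert-butyl(chloro)dimethylsilane, CC(C)(C)[Si](C)(C)Cl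
Why: Silylation; the oxygen cis to iodine now carries the silyl group that will leave together with the tether, the trans oxygen the one that stays.

Step 5
Reactants: 6 tert-butyl{[(2E)-2-({[tert-butyl(diphenyl)silyl]oxy}methyl)-3-iodoprop-2-en-1-yl]oxy}dimethylsilane; 7 prop-2-enal (acrolein)
Product: 8 (3R,4E)-5-({[tert-butyl(dimethyl)silyl]oxy}methyl)-6-{[tert-butyl(diphenyl)silyl]oxy}hexa-1,4-dien-3-ol (fragment 1)
Conditions: CrCl2 (10 mol %), chiral oxazoline–sulfonamide ligand (11 mol %, enantiomer that directs Si-face addition), 1,8-bis(dimethylamino)naphthalene, NiCl2·(2,9-dimethyl-1,10-phenanthroline) (2 mol %), Mn, Cp2ZrCl2, LiCl, MeCN, rt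
Reagents that add atoms: none
Why: Catalytic asymmetric Nozaki–Hiyama–Kishi alkenylation: the alkenyl iodide adds oxidatively to nickel, transmetalates to the chiral chromium complex and adds 1,2 to acrolein with retention of olefin geometry. The ligand sets C6 (Si-face attack gives 6R), and no ester is present that could lactonise with the new hydroxyl.

Step 6
Reactants: 9 but-3-yn-1-ol
Product: 10 1-[(but-3-yn-1-yloxy)methyl]-4-methoxybenzene
Conditions: NaH, 4-methoxybenzyl chloride, n-Bu4NI (cat.), THF, 0 °C to rt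
Reagents that add atoms: 4-methoxybenzyl chloride, COc1ccc(CCl)cc1
Why: Williamson etherification; the PMB ether on the future C8 oxygen survives fluoride and is later removed oxidatively at neutral pH.

Step 7
Reactants: 10 1-[(but-3-yn-1-yloxy)methyl]-4-methoxybenzene; 11 oxirane
Product: 14 (3E)-6-[(4-methoxybenzyl)oxy]-4-methylhex-3-en-1-ol, via alkenyldimethylalane 12 (not isolated), via lithium alkenylalanate 13 (not isolated)
Conditions: Me3Al (2.5 equiv), Cp2ZrCl2 (0.25 equiv), CH2Cl2, 0 °C to rt; volatiles removed; n-BuLi, hexane/THF, −78 °C; oxirane, −78 to 0 °C; aq. potassium sodium tartrate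
Reagents that add atoms: trimethylaluminium, C[Al](C)C
Why: Zirconium-catalysed Negishi carboalumination adds methyl and aluminium syn across the alkyne with methyl on the internal carbon, which fixes the E geometry of the future C1=C10. The alanate formed with n-BuLi opens oxirane with retention at the alkenyl carbon.

Step 8
Reactants: 14 (3E)-6-[(4-methoxybenzyl)oxy]-4-methylhex-3-en-1-ol
Product: 15 (3E)-6-[(4-methoxybenzyl)oxy]-4-methylhex-3-enal
Conditions: Dess–Martin periodinane, NaHCO3, CH2Cl2, 0 °C; used crude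
Reagents that add atoms: none
Why: Dess–Martin oxidation under buffered, non-basic conditions should give the β,γ-unsaturated aldehyde without migration of the double bond into conjugation.

Step 9
Reactants: 15 (3E)-6-[(4-methoxybenzyl)oxy]-4-methylhex-3-enal; 16 2-bromoprop-1-ene
Product: 17 (3S,5E)-8-[(4-methoxybenzyl)oxy]-2,6-dimethylocta-1,5-dien-3-ol
Conditions: CrCl2 (10 mol %), chiral oxazoline–sulfonamide ligand (11 mol %, enantiomer that directs Re-face addition), 1,8-bis(dimethylamino)naphthalene, NiCl2·(2,9-dimethyl-1,10-phenanthroline) (2 mol %), Mn, Cp2ZrCl2, LiCl, MeCN, rt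
Reagents that add atoms: none
Why: Catalytic asymmetric Nozaki–Hiyama–Kishi reaction of a 2-haloalkene; the chiral chromium complex controls Re-face addition, which gives 3S. The neutral conditions should leave the skipped enal unisomerised.

Step 10
Reactants: 17 (3S,5E)-8-[(4-methoxybenzyl)oxy]-2,6-dimethylocta-1,5-dien-3-ol
Product: 18 (2S)-1-[(2R,3R)-3-{2-[(4-methoxybenzyl)oxy]ethyl}-3-methyloxiran-2-yl]-3-methylbut-3-en-2-ol (fragment 2)
Conditions: D-fructose-derived Shi ketone (0.3 equiv), KHSO5 (as Oxone, 2KHSO5·KHSO4·K2SO4), K2CO3, n-Bu4NHSO4, MeCN/dimethoxymethane/aq. buffer (pH 10.5), 0 °C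
Reagents that add atoms: potassium peroxymonosulfate, [K+].[O-]S(=O)(=O)OO
Why: Shi epoxidation: the chiral dioxirane epoxidises the electron-rich trisubstituted E-olefin through a spiro transition state and gives the (R,R) epoxide by reagent control. The 1,1-disubstituted olefin, deactivated by the allylic hydroxyl, reacts much more slowly.

Step 11
Reactants: 19 (2E)-2-methylbut-2-en-1-ol
Product: 20 [(2R,3R)-2,3-dimethyloxiran-2-yl]methanol
Conditions: Ti(OiPr)4 (cat.), D-(−)-diisopropyl tartrate (cat.), t-BuOOH, 4 Å molecular sieves, CH2Cl2, −20 °C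
Reagents that add atoms: tert-butyl hydroperoxide, CC(C)(C)OO
Why: Sharpless asymmetric epoxidation; with the D-(−)-tartrate the E-allylic alcohol gives the (2R,3R) epoxy alcohol, and the two methyl groups stay cis.

Step 12
Reactants: 20 [(2R,3R)-2,3-dimethyloxiran-2-yl]methanol
Product: 21 (2S,3R)-2,3-dimethyloxirane-2-carboxylic acid
Conditions: RuCl3 hydrate (2 mol %), NaIO4, MeCN/EtOAc/H2O, rt
Reagents that add atoms: water, O
Why: Ruthenium tetroxide, formed catalytically from RuCl3 and NaIO4, oxidises the primary alcohol through the aldehyde hydrate to the acid without opening the epoxide. The C2 descriptor changes from R to S only because the substituent priorities change.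

Step 13
Reactants: 18 (2S)-1-[(2R,3R)-3-{2-[(4-methoxybenzyl)oxy]ethyl}-3-methyloxiran-2-yl]-3-methylbut-3-en-2-ol; 22 dichlorodi(propan-2-yl)silane; 8 (3R,4E)-5-({[tert-butyl(dimethyl)silyl]oxy}methyl)-6-{[tert-butyl(diphenyl)silyl]oxy}hexa-1,4-dien-3-ol
Product: 24 {[(3R,4E)-5-({[tert-butyl(dimethyl)silyl]oxy}methyl)-6-{[tert-butyl(diphenyl)silyl]oxy}hexa-1,4-dien-3-yl]oxy}{[(2S)-1-[(2R,3R)-3-{2-[(4-methoxybenzyl)oxy]ethyl}-3-methyloxiran-2-yl]-3-methylbut-3-en-2-yl]oxy}di(propan-2-yl)silane, via chlorosilyl ether 23 (not isolated)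
Conditions: 18, iPr2SiCl2 (3 equiv), imidazole, CH2Cl2, 0 °C; excess silane removed in vacuo; then 8, imidazole, DMF, rt
Reagents that add atoms: none
Why: Stepwise silylation: the more hindered alcohol 18 is silylated first with excess 22 to the monochloride 23, which then silylates 8. The isopropyl groups make the mixed silaketal stable to chromatography, and no stereocentre is touched.

Step 14
Reactants: 24 {[(3R,4E)-5-({[tert-butyl(dimethyl)silyl]oxy}methyl)-6-{[tert-butyl(diphenyl)silyl]oxy}hexa-1,4-dien-3-yl]oxy}{[(2S)-1-[(2R,3R)-3-{2-[(4-methoxybenzyl)oxy]ethyl}-3-methyloxiran-2-yl]-3-methylbut-3-en-2-yl]oxy}di(propan-2-yl)silane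
Product: 25 (4S,7S)-7-[(1E)-2-({[tert-butyl(dimethyl)silyl]oxy}methyl)-3-{[tert-butyl(diphenyl)silyl]oxy}prop-1-en-1-yl]-4-{[(2R,3R)-3-{2-[(4-methoxybenzyl)oxy]ethyl}-3-methyloxiran-2-yl]methyl}-5-methyl-2,2-di(propan-2-yl)-4,7-dihydro-1,3,2-dioxasilepine
Conditions: second-generation Grubbs catalyst (10 mol %), toluene (2 mM), 80 °C, argon sparge
Reagents that add atoms: none
Why: The ruthenium alkylidene initiates at the monosubstituted C5 vinyl group of 24, the most accessible olefin, and the resulting C5 carbene undergoes cycloaddition and cycloreversion with the 1,1-disubstituted C4 isopropenyl group held close by the O–Si–O bridge, releasing ethene. The closest known reaction type is the temporary silicon-tethered ring-closing metathesis of bis(allyloxy)silanes to dioxasilepines with trisubstituted olefins. The one ring that closes is the seven-membered 1,3-dioxa-2-silacyclohept-5-ene, formed by ring-closing olefin metathesis with both olefin carbons inside the ring; a ring of this size holds only a cis olefin, which is the Z-trisubstituted C4=C5 bond. No stereocentre is formed: C3 and C6 come unchanged from 18 and 8, and the descriptor at C6 changes from R to S only because the ring olefin now outranks the side-chain olefin. The selectivity needed is chemoselectivity among the olefins, and the substrate secures it: the trisubstituted C7=C11 bond is shielded by two silyloxymethyl groups and could only close a three-membered ring with C5, while the isopropenyl group is too hindered to react other than intramolecularly. The two isopropyl groups on silicon (gem-dialkyl effect) and high dilution favour ring closure over dimerisation at the vinyl group, and the epoxide, PMB ether and silyl ethers are inert to the catalyst. The step forms the first carbon–carbon bond between fragment 1 and fragment 2.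

Step 15
Reactants: 25 (4S,7S)-7-[(1E)-2-({[tert-butyl(dimethyl)silyl]oxy}methyl)-3-{[tert-butyl(diphenyl)silyl]oxy}prop-1-en-1-yl]-4-{[(2R,3R)-3-{2-[(4-methoxybenzyl)oxy]ethyl}-3-methyloxiran-2-yl]methyl}-5-methyl-2,2-di(propan-2-yl)-4,7-dihydro-1,3,2-dioxasilepine
Product: 26 (2E,4S,5Z,7S)-2-({[tert-butyl(diphenyl)silyl]oxy}methyl)-8-[(2R,3R)-3-{2-[(4-methoxybenzyl)oxy]ethyl}-3-methyloxiran-2-yl]-6-methylocta-2,5-diene-1,4,7-triol
Conditions: HF·pyridine, pyridine, THF, 0 °C to rt
Reagents that add atoms: none
Why: Buffered HF·pyridine cleaves the silaketal and the primary TBS ether much faster than the primary TBDPS ether and is known to spare trisubstituted epoxides. This frees the C3, C6 and C12 hydroxyls while C13 stays protected.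

Step 16
Reactants: 26 (2E,4S,5Z,7S)-2-({[tert-butyl(diphenyl)silyl]oxy}methyl)-8-[(2R,3R)-3-{2-[(4-methoxybenzyl)oxy]ethyl}-3-methyloxiran-2-yl]-6-methylocta-2,5-diene-1,4,7-triol
Product: 29 (5R)-3-({[tert-butyl(diphenyl)silyl]oxy}methyl)-5-[(1Z,3S)-3-hydroxy-4-[(2R,3R)-3-{2-[(4-methoxybenzyl)oxy]ethyl}-3-methyloxiran-2-yl]-2-methylbut-1-en-1-yl]furan-2(5H)-one, via hydroxy enal 27 (not isolated), via lactol 28 (not isolated)
Conditions: TEMPO (0.2 equiv), PhI(OAc)2 (2.2 equiv), CH2Cl2, 0 °C to rt
Reagents that add atoms: none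
Why: The oxoammonium oxidant takes the primary allylic alcohol selectively to the Z-enal 27, which closes with the cis C6 hydroxyl to lactol 28 and is oxidised on to the butenolide (oxidative lactonisation of a Z-2-ene-1,4-diol). This ties up O6 and leaves the secondary C3 hydroxyl as the only free alcohol.

Step 17
Reactants: 29 (5R)-3-({[tert-butyl(diphenyl)silyl]oxy}methyl)-5-[(1Z,3S)-3-hydroxy-4-[(2R,3R)-3-{2-[(4-methoxybenzyl)oxy]ethyl}-3-methyloxiran-2-yl]-2-methylbut-1-en-1-yl]furan-2(5H)-one; 30 (2R)-2-methylbutanoic acid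
Product: 31 (2S,3Z)-4-[(2R)-4-({[tert-butyl(diphenyl)silyl]oxy}methyl)-5-oxo-2,5-dihydrofuran-2-yl]-1-[(2R,3R)-3-{2-[(4-methoxybenzyl)oxy]ethyl}-3-methyloxiran-2-yl]-3-methylbut-3-en-2-yl (2R)-2-methylbutanoate
Conditions: EDC·HCl, DMAP (cat.), CH2Cl2, 0 °C to rt
Reagents that add atoms: none
Why: Carbodiimide (Steglich) esterification of the only free hydroxyl; at 0 °C with catalytic DMAP the α-stereocentre of the acid is not expected to epimerise.

Step 18
Reactants: 31 (2S,3Z)-4-[(2R)-4-({[tert-butyl(diphenyl)silyl]oxy}methyl)-5-oxo-2,5-dihydrofuran-2-yl]-1-[(2R,3R)-3-{2-[(4-methoxybenzyl)oxy]ethyl}-3-methyloxiran-2-yl]-3-methylbut-3-en-2-yl (2R)-2-methylbutanoate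
Product: 32 (2S,3Z)-4-[(2R)-4-(hydroxymethyl)-5-oxo-2,5-dihydrofuran-2-yl]-1-[(2R,3R)-3-{2-[(4-methoxybenzyl)oxy]ethyl}-3-methyloxiran-2-yl]-3-methylbut-3-en-2-yl (2R)-2-methylbutanoate
Conditions: n-Bu4NF, AcOH (1:1), THF, 0 °C to rt
Reagents that add atoms: none
Why: Fluoride buffered with acetic acid removes the TBDPS group without deprotonating the butenolide γ-position (C6) or cleaving the esters.

Step 19
Reactants: 32 (2S,3Z)-4-[(2R)-4-(hydroxymethyl)-5-oxo-2,5-dihydrofuran-2-yl]-1-[(2R,3R)-3-{2-[(4-methoxybenzyl)oxy]ethyl}-3-methyloxiran-2-yl]-3-methylbut-3-en-2-yl (2R)-2-methylbutanoate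
Product: 33 (2S,3Z)-4-[(2R)-4-(bromomethyl)-5-oxo-2,5-dihydrofuran-2-yl]-1-[(2R,3R)-3-{2-[(4-methoxybenzyl)oxy]ethyl}-3-methyloxiran-2-yl]-3-methylbut-3-en-2-yl (2R)-2-methylbutanoate
Conditions: CBr4, PPh3, CH2Cl2, 0 °C
Reagents that add atoms: carbon tetrabromide, BrC(Br)(Br)Br
Why: Appel bromination converts the primary allylic alcohol into the bromide under neutral conditions; the epoxide, esters and PMB ether are inert at 0 °C.

Step 20
Reactants: 33 (2S,3Z)-4-[(2R)-4-(bromomethyl)-5-oxo-2,5-dihydrofuran-2-yl]-1-[(2R,3R)-3-{2-[(4-methoxybenzyl)oxy]ethyl}-3-methyloxiran-2-yl]-3-methylbut-3-en-2-yl (2R)-2-methylbutanoate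
Product: 34 (2S,3Z)-4-[(2R)-4-(bromomethyl)-5-oxo-2,5-dihydrofuran-2-yl]-1-[(2R,3R)-3-(2-hydroxyethyl)-3-methyloxiran-2-yl]-3-methylbut-3-en-2-yl (2R)-2-methylbutanoate
Conditions: DDQ, CH2Cl2/aq. NaH2PO4–Na2HPO4 buffer (pH 7), 0 °C
Reagents that add atoms: none
Why: Oxidative cleavage of the PMB ether by DDQ at neutral pH is compatible with the allylic bromide, which would not survive fluoride or base.

Step 21
Reactants: 34 (2S,3Z)-4-[(2R)-4-(bromomethyl)-5-oxo-2,5-dihydrofuran-2-yl]-1-[(2R,3R)-3-(2-hydroxyethyl)-3-methyloxiran-2-yl]-3-methylbut-3-en-2-yl (2R)-2-methylbutanoate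
Product: 35 (2S,3Z)-4-[(2R)-4-(bromomethyl)-5-oxo-2,5-dihydrofuran-2-yl]-3-methyl-1-[(2R,3R)-3-methyl-3-(2-oxoethyl)oxiran-2-yl]but-3-en-2-yl (2R)-2-methylbutanoate
Conditions: Dess–Martin periodinane, NaHCO3, CH2Cl2, 0 °C; used at once
Reagents that add atoms: none
Why: Buffered Dess–Martin oxidation gives the aldehyde without base; the β,γ-epoxy aldehyde is prone to β-elimination and is carried on immediately.

Step 22
Reactants: 35 (2S,3Z)-4-[(2R)-4-(bromomethyl)-5-oxo-2,5-dihydrofuran-2-yl]-3-methyl-1-[(2R,3R)-3-methyl-3-(2-oxoethyl)oxiran-2-yl]but-3-en-2-yl (2R)-2-methylbutanoate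
Product: 37 (1R,3S,4Z,6R,7R,8S,10R)-1,10-epoxy-8-hydroxy-3-{[(2R)-2-methylbutanoyl]oxy}germacra-4,11(13)-dien-12,6-olide, via allylchromium dichloride 36 (not isolated)
Conditions: CrCl2 (6 equiv), THF (1 mM, slow addition of 35), rt
Reagents that add atoms: none
Why: Intramolecular Nozaki–Hiyama–Kishi allylation: divalent chromium converts the allylic bromide into the allylchromium 36 (trivalent chromium), which adds through C7 to the aldehyde in a six-membered chair transition state and forms C7–C8, the ten-membered ring and the exocyclic C11=C13. C8 should approach the butenolide face anti to the C5 substituent on C6 (7R, trans-lactone). With the ring-locked allyl geometry (C6 trans to the CH2Cr carbon) and C9 pseudo-equatorial, the chair is expected to give 8S, as it does in intermolecular additions of 3-(bromomethyl)butenolides.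

Step 23
Reactants: 37 (1R,3S,4Z,6R,7R,8S,10R)-1,10-epoxy-8-hydroxy-3-{[(2R)-2-methylbutanoyl]oxy}germacra-4,11(13)-dien-12,6-olide; 21 (2S,3R)-2,3-dimethyloxirane-2-carboxylic acid
Product: 38 (1R,3S,4Z,6R,7R,8R,10R)-8-{[(2S,3R)-2,3-dimethyloxirane-2-carbonyl]oxy}-1,10-epoxy-3-{[(2R)-2-methylbutanoyl]oxy}germacra-4,11(13)-dien-12,6-olide (CNP0265335.4)
Conditions: PPh3, diisopropyl azodicarboxylate, toluene, 0 °C to rt
Reagents that add atoms: none
Why: Mitsunobu esterification: the C8 hydroxyl is activated as the oxyphosphonium ion and displaced by the carboxylate of 21 with inversion, which gives the required 8R ester. It also avoids acylating a hindered alcohol with an α-quaternary acid by addition–elimination.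

## Compound list

1 | methyl prop-2-ynoate (methyl propiolate) | C#CC(=O)OC | starting material
2 | formaldehyde | C=O | starting material
3 | methyl (2Z)-2-(hydroxymethyl)-3-iodoprop-2-enoate | COC(=O)/C(CO)=C\I | intermediate
4 | methyl (2Z)-2-({[tert-butyl(diphenyl)silyl]oxy}methyl)-3-iodoprop-2-enoate | COC(=O)/C(CO[Si](c1ccccc1)(c1ccccc1)C(C)(C)C)=C\I | intermediate
5 | (2E)-2-({[tert-butyl(diphenyl)silyl]oxy}methyl)-3-iodoprop-2-en-1-ol (iodine cis to CH2OH) | OC/C(CO[Si](c1ccccc1)(c1ccccc1)C(C)(C)C)=C\I | intermediate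
6 | tert-butyl{[(2E)-2-({[tert-butyl(diphenyl)silyl]oxy}methyl)-3-iodoprop-2-en-1-yl]oxy}dimethylsilane (iodine cis to CH2OTBS) | CC(C)(C)[Si](C)(C)OC/C(CO[Si](c1ccccc1)(c1ccccc1)C(C)(C)C)=C\I | intermediate
7 | prop-2-enal (acrolein) | C=CC=O | starting material
8 | (3R,4E)-5-({[tert-butyl(dimethyl)silyl]oxy}methyl)-6-{[tert-butyl(diphenyl)silyl]oxy}hexa-1,4-dien-3-ol (fragment 1; C6–O cis to CH2OTBS) | C=C[C@@H](O)/C=C(/CO[Si](c1ccccc1)(c1ccccc1)C(C)(C)C)CO[Si](C)(C)C(C)(C)C | intermediate
9 | but-3-yn-1-ol | C#CCCO | starting material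
10 | 1-[(but-3-yn-1-yloxy)methyl]-4-methoxybenzene | C#CCCOCc1ccc(OC)cc1 | intermediate
11 | oxirane (ethylene oxide) | C1CO1 | starting material
12 | [(1E)-4-[(4-methoxybenzyl)oxy]-2-methylbut-1-en-1-yl]dimethylalumane | C[Al](C)/C=C(\C)CCOCc1ccc(OC)cc1 | intermediate
13 | lithium butyl[(1E)-4-[(4-methoxybenzyl)oxy]-2-methylbut-1-en-1-yl]dimethylaluminate | [Li+].CCCC[Al-](C)(C)/C=C(\C)CCOCc1ccc(OC)cc1 | intermediate
14 | (3E)-6-[(4-methoxybenzyl)oxy]-4-methylhex-3-en-1-ol | OCC/C=C(\C)CCOCc1ccc(OC)cc1 | intermediate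
15 | (3E)-6-[(4-methoxybenzyl)oxy]-4-methylhex-3-enal | O=CC/C=C(\C)CCOCc1ccc(OC)cc1 | intermediate
16 | 2-bromoprop-1-ene | CC(Br)=C | starting material
17 | (3S,5E)-8-[(4-methoxybenzyl)oxy]-2,6-dimethylocta-1,5-dien-3-ol | C=C(C)[C@@H](O)C/C=C(\C)CCOCc1ccc(OC)cc1 | intermediate
18 | (2S)-1-[(2R,3R)-3-{2-[(4-methoxybenzyl)oxy]ethyl}-3-methyloxiran-2-yl]-3-methylbut-3-en-2-ol (fragment 2) | C=C(C)[C@@H](O)C[C@H]1O[C@]1(C)CCOCc1ccc(OC)cc1 | intermediate
19 | (2E)-2-methylbut-2-en-1-ol (tiglyl alcohol) | C/C=C(\C)CO | starting material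
20 | [(2R,3R)-2,3-dimethyloxiran-2-yl]methanol | OC[C@@]1(C)O[C@@H]1C | intermediate
21 | (2S,3R)-2,3-dimethyloxirane-2-carboxylic acid | OC(=O)[C@@]1(C)O[C@@H]1C | intermediate
22 | dichlorodi(propan-2-yl)silane | CC(C)[Si](Cl)(Cl)C(C)C | starting material
23 | chloro{[(2S)-1-[(2R,3R)-3-{2-[(4-methoxybenzyl)oxy]ethyl}-3-methyloxiran-2-yl]-3-methylbut-3-en-2-yl]oxy}di(propan-2-yl)silane | C=C(C)[C@@H](O[Si](Cl)(C(C)C)C(C)C)C[C@H]1O[C@]1(C)CCOCc1ccc(OC)cc1 | intermediate
24 | {[(3R,4E)-5-({[tert-butyl(dimethyl)silyl]oxy}methyl)-6-{[tert-butyl(diphenyl)silyl]oxy}hexa-1,4-dien-3-yl]oxy}{[(2S)-1-[(2R,3R)-3-{2-[(4-methoxybenzyl)oxy]ethyl}-3-methyloxiran-2-yl]-3-methylbut-3-en-2-yl]oxy}di(propan-2-yl)silane (silaketal of O6 of 8 and O3 of 18) | C=C[C@H](/C=C(/CO[Si](c1ccccc1)(c1ccccc1)C(C)(C)C)CO[Si](C)(C)C(C)(C)C)O[Si](C(C)C)(C(C)C)O[C@H](C(C)=C)C[C@H]1O[C@]1(C)CCOCc1ccc(OC)cc1 | intermediate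
25 | (4S,7S)-7-[(1E)-2-({[tert-butyl(dimethyl)silyl]oxy}methyl)-3-{[tert-butyl(diphenyl)silyl]oxy}prop-1-en-1-yl]-4-{[(2R,3R)-3-{2-[(4-methoxybenzyl)oxy]ethyl}-3-methyloxiran-2-yl]methyl}-5-methyl-2,2-di(propan-2-yl)-4,7-dihydro-1,3,2-dioxasilepine | CC1=C[C@H](/C=C(/CO[Si](c2ccccc2)(c2ccccc2)C(C)(C)C)CO[Si](C)(C)C(C)(C)C)O[Si](C(C)C)(C(C)C)O[C@H]1C[C@H]2O[C@]2(C)CCOCc2ccc(OC)cc2 | intermediate
26 | (2E,4S,5Z,7S)-2-({[tert-butyl(diphenyl)silyl]oxy}methyl)-8-[(2R,3R)-3-{2-[(4-methoxybenzyl)oxy]ethyl}-3-methyloxiran-2-yl]-6-methylocta-2,5-diene-1,4,7-triol | OC/C(CO[Si](c1ccccc1)(c1ccccc1)C(C)(C)C)=C\[C@H](O)/C=C(/C)[C@@H](O)C[C@H]1O[C@]1(C)CCOCc1ccc(OC)cc1 | intermediate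
27 | (2Z,4R,5Z,7S)-2-({[tert-butyl(diphenyl)silyl]oxy}methyl)-4,7-dihydroxy-8-[(2R,3R)-3-{2-[(4-methoxybenzyl)oxy]ethyl}-3-methyloxiran-2-yl]-6-methylocta-2,5-dienal | O=C/C(CO[Si](c1ccccc1)(c1ccccc1)C(C)(C)C)=C\[C@H](O)/C=C(/C)[C@@H](O)C[C@H]1O[C@]1(C)CCOCc1ccc(OC)cc1 | intermediate
28 | (5R)-3-({[tert-butyl(diphenyl)silyl]oxy}methyl)-5-[(1Z,3S)-3-hydroxy-4-[(2R,3R)-3-{2-[(4-methoxybenzyl)oxy]ethyl}-3-methyloxiran-2-yl]-2-methylbut-1-en-1-yl]-2,5-dihydrofuran-2-ol (both C2 epimers) | CC(C)(C)[Si](c1ccccc1)(c1ccccc1)OCC1=C[C@H](OC1O)/C=C(/C)[C@@H](O)C[C@H]2O[C@]2(C)CCOCc2ccc(OC)cc2 | intermediate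
29 | (5R)-3-({[tert-butyl(diphenyl)silyl]oxy}methyl)-5-[(1Z,3S)-3-hydroxy-4-[(2R,3R)-3-{2-[(4-methoxybenzyl)oxy]ethyl}-3-methyloxiran-2-yl]-2-methylbut-1-en-1-yl]furan-2(5H)-one | CC(C)(C)[Si](c1ccccc1)(c1ccccc1)OCC1=C[C@H](OC1=O)/C=C(/C)[C@@H](O)C[C@H]2O[C@]2(C)CCOCc2ccc(OC)cc2 | intermediate
30 | (2R)-2-methylbutanoic acid | CC[C@@H](C)C(=O)O | starting material
31 | (2S,3Z)-4-[(2R)-4-({[tert-butyl(diphenyl)silyl]oxy}methyl)-5-oxo-2,5-dihydrofuran-2-yl]-1-[(2R,3R)-3-{2-[(4-methoxybenzyl)oxy]ethyl}-3-methyloxiran-2-yl]-3-methylbut-3-en-2-yl (2R)-2-methylbutanoate | CC(C)(C)[Si](c1ccccc1)(c1ccccc1)OCC1=C[C@H](OC1=O)/C=C(/C)[C@@H](OC(=O)[C@H](C)CC)C[C@H]2O[C@]2(C)CCOCc2ccc(OC)cc2 | intermediate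
32 | (2S,3Z)-4-[(2R)-4-(hydroxymethyl)-5-oxo-2,5-dihydrofuran-2-yl]-1-[(2R,3R)-3-{2-[(4-methoxybenzyl)oxy]ethyl}-3-methyloxiran-2-yl]-3-methylbut-3-en-2-yl (2R)-2-methylbutanoate | OCC1=C[C@H](OC1=O)/C=C(/C)[C@@H](OC(=O)[C@H](C)CC)C[C@H]2O[C@]2(C)CCOCc2ccc(OC)cc2 | intermediate
33 | (2S,3Z)-4-[(2R)-4-(bromomethyl)-5-oxo-2,5-dihydrofuran-2-yl]-1-[(2R,3R)-3-{2-[(4-methoxybenzyl)oxy]ethyl}-3-methyloxiran-2-yl]-3-methylbut-3-en-2-yl (2R)-2-methylbutanoate | BrCC1=C[C@H](OC1=O)/C=C(/C)[C@@H](OC(=O)[C@H](C)CC)C[C@H]2O[C@]2(C)CCOCc2ccc(OC)cc2 | intermediate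
34 | (2S,3Z)-4-[(2R)-4-(bromomethyl)-5-oxo-2,5-dihydrofuran-2-yl]-1-[(2R,3R)-3-(2-hydroxyethyl)-3-methyloxiran-2-yl]-3-methylbut-3-en-2-yl (2R)-2-methylbutanoate | BrCC1=C[C@H](OC1=O)/C=C(/C)[C@@H](OC(=O)[C@H](C)CC)C[C@H]2O[C@]2(C)CCO | intermediate
35 | (2S,3Z)-4-[(2R)-4-(bromomethyl)-5-oxo-2,5-dihydrofuran-2-yl]-3-methyl-1-[(2R,3R)-3-methyl-3-(2-oxoethyl)oxiran-2-yl]but-3-en-2-yl (2R)-2-methylbutanoate | BrCC1=C[C@H](OC1=O)/C=C(/C)[C@@H](OC(=O)[C@H](C)CC)C[C@H]2O[C@]2(C)CC=O | intermediate
36 | dichloro{[(5R)-5-{(1Z,3S)-2-methyl-3-{[(2R)-2-methylbutanoyl]oxy}-4-[(2R,3R)-3-methyl-3-(2-oxoethyl)oxiran-2-yl]but-1-en-1-yl}-2-oxo-2,5-dihydrofuran-3-yl]methyl}chromium | Cl[Cr](Cl)CC1=C[C@H](OC1=O)/C=C(/C)[C@@H](OC(=O)[C@H](C)CC)C[C@H]2O[C@]2(C)CC=O | intermediate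
37 | (1R,3S,4Z,6R,7R,8S,10R)-1,10-epoxy-8-hydroxy-3-{[(2R)-2-methylbutanoyl]oxy}germacra-4,11(13)-dien-12,6-olide (8-epi alcohol) | C=C1C(=O)O[C@@H]2/C=C(/C)[C@@H](OC(=O)[C@H](C)CC)C[C@H]3O[C@]3(C)C[C@H](O)[C@@H]12 | intermediate
38 | (1R,3S,4Z,6R,7R,8R,10R)-8-{[(2S,3R)-2,3-dimethyloxirane-2-carbonyl]oxy}-1,10-epoxy-3-{[(2R)-2-methylbutanoyl]oxy}germacra-4,11(13)-dien-12,6-olide | C=C1C(=O)O[C@@H]2/C=C(/C)[C@@H](OC(=O)[C@H](C)CC)C[C@H]3O[C@]3(C)C[C@@H](OC(=O)[C@@]3(C)O[C@@H]3C)[C@@H]12 | target

## Step count and risks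

Total step count: 23. Longest linear sequence: 16 steps (steps 1–5 or 6–10, then 13–23).

**Step 14 (key step).** The most likely failure is slow closure onto the hindered, oxygen-flanked isopropenyl group, so that the carbene at C5 is consumed by intermolecular metathesis at the vinyl group or the catalyst decays first. The fallback is a relay ring-closing metathesis that delivers ruthenium directly to C4.
- It sets out from 14. Shi epoxidation under the conditions of step 10 gives 2-[(2R,3R)-3-{2-[(4-methoxybenzyl)oxy]ethyl}-3-methyloxiran-2-yl]ethan-1-ol F1, and Dess–Martin oxidation gives the aldehyde [(2R,3R)-3-{2-[(4-methoxybenzyl)oxy]ethyl}-3-methyloxiran-2-yl]acetaldehyde F2.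
- Separately, but-2-yn-1-ol is converted with NaAlH2(OCH2CH2OMe)2 and then iodine into (2Z)-3-iodobut-2-en-1-ol F3, which is O-allylated (NaH, allyl bromide) to 3-{[(2Z)-3-iodobut-2-en-1-yl]oxy}prop-1-ene F4.
- Asymmetric Nozaki–Hiyama–Kishi coupling of F2 with F4 under the conditions of step 9 gives the relay alcohol (2S,3Z)-1-[(2R,3R)-3-{2-[(4-methoxybenzyl)oxy]ethyl}-3-methyloxiran-2-yl]-3-methyl-5-(prop-2-en-1-yloxy)pent-3-en-2-ol F5.
- Silylation with 22 and then 8 as in step 13 gives the relay silaketal F6 (the analogue of 24 in which the isopropenyl CH2 is replaced by CH–CH2–O–allyl).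
- With the second-generation Grubbs catalyst the carbene forms at the terminal allyl ether, expels 2,5-dihydrofuran and is thereby placed on C4, from where it closes onto the C5 vinyl group. The route is rejoined at 25.

**Step 22.** Two things may go wrong. The allylchromium may be consumed by protonation or intermolecular coupling before the ten-membered ring closes. The ring strain of the closing macrocycle may also override the chair model, so that the facial selectivity at C8 (or C7) differs from the one assumed. The fallback sets out from 35 and uses an indium-mediated Barbier ring closure (In powder, THF/H2O, high dilution). The allylindium tolerates water and, for allyl halides carrying a carbonyl group at the central carbon, is often reported to favour the opposite simple diastereoselectivity. If the 8S alcohol 37 forms, the route continues unchanged. If the 8R alcohol (1R,3S,4Z,6R,7R,8R,10R)-1,10-epoxy-8-hydroxy-3-{[(2R)-2-methylbutanoyl]oxy}germacra-4,11(13)-dien-12,6-olide F7 forms, it is esterified with 21 with retention under Yamaguchi conditions (2,4,6-trichlorobenzoyl chloride, Et3N, then DMAP, toluene), which rejoins the route at 38.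

**Step 23.** The activated C8 oxygen may be lost by elimination toward C7, whose hydrogen is allylic and vinylogously acidic, or displacement may fail because the carbinol is hindered. The fallback sets out from 37 and replaces inversion by substitution with inversion by redox. Dess–Martin oxidation gives the 8-ketone (1R,3S,4Z,6R,7S,10R)-1,10-epoxy-3-{[(2R)-2-methylbutanoyl]oxy}-8-oxogermacra-4,11(13)-dien-12,6-olide F8. Luche reduction (NaBH4, CeCl3·7H2O, MeOH, −78 °C) is then used to reach the 8R alcohol F7; the facial outcome of this reduction is not predictable and is the open point of this fallback. Yamaguchi esterification of F7 with 21 returns to the route at 38.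

**Step 5.** Face discrimination on the small, unhindered acrolein may be insufficient, and acrolein may polymerise under the Lewis-acidic conditions, so the enantiomeric purity or yield of 8 may be low. The fallback sets out from 6 and 7.
- A ligand-free Nozaki–Hiyama–Kishi reaction (CrCl2, NiCl2 cat., DMF) gives racemic 5-({[tert-butyl(dimethyl)silyl]oxy}methyl)-6-{[tert-butyl(diphenyl)silyl]oxy}hexa-1,4-dien-3-ol F9.
- Kinetic resolution with Candida antarctica lipase B and vinyl acetate acylates the R enantiomer, as the empirical rule for secondary alcohols with one small (vinyl) and one large substituent predicts. This gives the acetate (3R,4E)-5-({[tert-butyl(dimethyl)silyl]oxy}methyl)-6-{[tert-butyl(diphenyl)silyl]oxy}hexa-1,4-dien-3-yl acetate F10 and leaves the (3S)-alcohol F11.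
- Methanolysis of F10 (K2CO3, MeOH) returns to the route at 8.

**Step 9.** Enantioselectivity may again be insufficient, or the skipped enal may isomerise into conjugation before it is consumed. The fallback sets out from 15. Addition of CH2=C(CH3)MgBr (THF, −78 °C) gives racemic 8-[(4-methoxybenzyl)oxy]-2,6-dimethylocta-1,5-dien-3-ol F12. Dess–Martin oxidation gives the enone (5E)-8-[(4-methoxybenzyl)oxy]-2,6-dimethylocta-1,5-dien-3-one F13. Corey–Bakshi–Shibata reduction with the (R)-2-methyl-oxazaborolidine and BH3·SMe2 treats the isopropenyl group as the large substituent and should deliver the 3S alcohol, which rejoins the route at 17.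

## Further compounds

F1 | step 14 | 2-[(2R,3R)-3-{2-[(4-methoxybenzyl)oxy]ethyl}-3-methyloxiran-2-yl]ethan-1-ol | OCC[C@H]1O[C@]1(C)CCOCc1ccc(OC)cc1
F2 | step 14 | [(2R,3R)-3-{2-[(4-methoxybenzyl)oxy]ethyl}-3-methyloxiran-2-yl]acetaldehyde | O=CC[C@H]1O[C@]1(C)CCOCc1ccc(OC)cc1
F3 | step 14 | (2Z)-3-iodobut-2-en-1-ol | C/C(I)=C/CO
F4 | step 14 | 3-{[(2Z)-3-iodobut-2-en-1-yl]oxy}prop-1-ene | C=CCOC/C=C(/C)I
F5 | step 14 | (2S,3Z)-1-[(2R,3R)-3-{2-[(4-methoxybenzyl)oxy]ethyl}-3-methyloxiran-2-yl]-3-methyl-5-(prop-2-en-1-yloxy)pent-3-en-2-ol | C=CCOC/C=C(/C)[C@@H](O)C[C@H]1O[C@]1(C)CCOCc1ccc(OC)cc1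
F6 | step 14 | {[(3R,4E)-5-({[tert-butyl(dimethyl)silyl]oxy}methyl)-6-{[tert-butyl(diphenyl)silyl]oxy}hexa-1,4-dien-3-yl]oxy}{[(2S,3Z)-1-[(2R,3R)-3-{2-[(4-methoxybenzyl)oxy]ethyl}-3-methyloxiran-2-yl]-3-methyl-5-(prop-2-en-1-yloxy)pent-3-en-2-yl]oxy}di(propan-2-yl)silane | C=C[C@H](/C=C(/CO[Si](c1ccccc1)(c1ccccc1)C(C)(C)C)CO[Si](C)(C)C(C)(C)C)O[Si](C(C)C)(C(C)C)O[C@H](/C(C)=C\COCC=C)C[C@H]1O[C@]1(C)CCOCc1ccc(OC)cc1
F7 | step 22 | (1R,3S,4Z,6R,7R,8R,10R)-1,10-epoxy-8-hydroxy-3-{[(2R)-2-methylbutanoyl]oxy}germacra-4,11(13)-dien-12,6-olide | C=C1C(=O)O[C@@H]2/C=C(/C)[C@@H](OC(=O)[C@H](C)CC)C[C@H]3O[C@]3(C)C[C@@H](O)[C@@H]12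
F8 | step 23 | (1R,3S,4Z,6R,7S,10R)-1,10-epoxy-3-{[(2R)-2-methylbutanoyl]oxy}-8-oxogermacra-4,11(13)-dien-12,6-olide | C=C1C(=O)O[C@@H]2/C=C(/C)[C@@H](OC(=O)[C@H](C)CC)C[C@H]3O[C@]3(C)CC(=O)[C@@H]12
F9 | step 5 | racemic (4E)-5-({[tert-butyl(dimethyl)silyl]oxy}methyl)-6-{[tert-butyl(diphenyl)silyl]oxy}hexa-1,4-dien-3-ol | C=CC(O)/C=C(/CO[Si](c1ccccc1)(c1ccccc1)C(C)(C)C)CO[Si](C)(C)C(C)(C)C
F10 | step 5 | (3R,4E)-5-({[tert-butyl(dimethyl)silyl]oxy}methyl)-6-{[tert-butyl(diphenyl)silyl]oxy}hexa-1,4-dien-3-yl acetate | C=C[C@@H](OC(C)=O)/C=C(/CO[Si](c1ccccc1)(c1ccccc1)C(C)(C)C)CO[Si](C)(C)C(C)(C)C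
F11 | step 5 | (3S,4E)-5-({[tert-butyl(dimethyl)silyl]oxy}methyl)-6-{[tert-butyl(diphenyl)silyl]oxy}hexa-1,4-dien-3-ol | C=C[C@H](O)/C=C(/CO[Si](c1ccccc1)(c1ccccc1)C(C)(C)C)CO[Si](C)(C)C(C)(C)C
F12 | step 9 | racemic (5E)-8-[(4-methoxybenzyl)oxy]-2,6-dimethylocta-1,5-dien-3-ol | C=C(C)C(O)C/C=C(\C)CCOCc1ccc(OC)cc1
F13 | step 9 | (5E)-8-[(4-methoxybenzyl)oxy]-2,6-dimethylocta-1,5-dien-3-one | C=C(C)C(=O)C/C=C(\C)CCOCc1ccc(OC)cc1
A1 | alternative 1 | isoxazoline-bridged ten-membered lactone from the nitrile oxide cycloaddition | C[C@@]1(O[Si](C)(C)C)C[C@@H](O[Si](C)(C)C(C)(C)C)[C@H]2CC(=O)O[C@@H]2/C=C(/C)[C@@H]2CC1=NO2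
A2 | alternative 2 | ten-membered C8 alcohol from the Wittig–Still ring contraction | O[C@@H]1C/C(C)=C/C[C@H](OCc2ccc(OC)cc2)/C(C)=C\[C@@H](O[Si](C)(C)C(C)(C)C)[C@@H]1C(=C)CO[Si](C)(C)C(C)(C)C
A3 | alternative 3 | C3 alcohol of the C8-silylated germacranolide epoxide from the ring-closing alkenylation | C=C1C(=O)O[C@@H]2/C=C(/C)[C@@H](O)C[C@H]3O[C@]3(C)C[C@@H](O[Si](C)(C)C(C)(C)C)[C@@H]12
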